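## Retrosynthetic overview

1. The triacid comes from its tri-tert-butyl ester by acidolysis; the bicyclic ketal comes from a C1 lactol carrying the C3 and C4 hydroxyls by acid ketalisation.
2. The lactol comes from a side-chain alkyllithium adding once to the C1 carbonyl of a γ-lactone triester.
3. The γ-lactone comes from a butenolide made in the key step: an intermolecular vinylogous Mukaiyama aldol (C4–C5 bond) between a 5-silyloxy-2-furoate and a D-tartrate-derived α-keto diester, which sets both quaternary centres.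
4. The side chain comes from an Evans benzylation (methyl stereocentre), an E-selective Wittig reaction, diene hydroboration and iodination.
5. Ring order: the oxolane ring first (as butenolide/lactone from the aldol), the 1,3-dioxane ring last (ketalisation).

Assumption: the facial sense of the step 5 aldol follows the five-membered α-alkoxy chelate model; minor diastereomers are removed by chromatography after step 5 and the assignment is checked on the crystalline step 6 product.

## Route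

Step 1
Reactants: 1 (−)-di-tert-butyl D-tartrate
Product: 3 di-tert-butyl (2S,3S)-2-(benzyloxy)-3-hydroxybutanedioate, via stannylene acetal 2 (not isolated)
Conditions: Bu2SnO (1.05 equiv), toluene, reflux (Dean–Stark); then BnBr (1.2 equiv), CsF (2 equiv), DMF, rt
Reagents that add atoms: benzyl bromide, BrCc1ccccc1
Why: Stannylene-mediated Williamson mono-etherification: the tin acetal activates one oxygen of the C2-symmetric diol and the second is deactivated after the first alkylation, so mono-benzylation occurs without touching the stereocentres.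

Step 2
Reactants: 3 di-tert-butyl (2S,3S)-2-(benzyloxy)-3-hydroxybutanedioate
Product: 4 di-tert-butyl (2S)-2-(benzyloxy)-3-oxobutanedioate
Conditions: Dess–Martin periodinane (1.3 equiv), CH2Cl2, 0 °C to rt; pentane dilution, filtration; used crude at once
Reagents that add atoms: none
Why: Dess–Martin oxidation is neutral and base-free, so the enolisable (S) centre next to the new ketone survives if the keto ester is kept cold, not chromatographed and used immediately.

Step 3
Reactants: 5 furan-2(5H)-one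
Product: 6 2-(triisopropylsilyloxy)furan
Conditions: i-Pr3SiOTf, Et3N, CH2Cl2, 0 °C
Reagents that add atoms: triisopropylsilyl trifluoromethanesulfonate, CC(C)[Si](OS(=O)(=O)C(F)(F)F)(C(C)C)C(C)C
Why: Soft enolisation and O-silylation of the butenolide gives the aromatic 2-silyloxyfuran, with a bulky silyl group that survives the next metalation.

Step 4
Reactants: 6 2-(triisopropylsilyloxy)furan
Product: 8 tert-butyl 5-(triisopropylsilyloxy)furan-2-carboxylate, via 5-lithiofuran 7 (not isolated)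
Conditions: s-BuLi, TMEDA, THF, −78 to 0 °C; then cannulated into Boc2O, THF, −78 °C
Reagents that add atoms: di-tert-butyl dicarbonate, CC(C)(C)OC(=O)OC(=O)OC(C)(C)C
Why: α-Lithiation at the only free furan α-position (C5) followed by inverse-addition acylation installs the tert-butyl ester, the bulky silyl group blocking attack at silicon.

Step 5
Reactants: 4 di-tert-butyl (2S)-2-(benzyloxy)-3-oxobutanedioate; 8 tert-butyl 5-(triisopropylsilyloxy)furan-2-carboxylate
Product: 9 di-tert-butyl (2S,3S)-2-(benzyloxy)-3-[(2R)-2-(tert-butoxycarbonyl)-5-oxo-2,5-dihydrofuran-2-yl]-3-hydroxybutanedioate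
Conditions: TiCl4 (1.1 equiv), CH2Cl2, −78 °C, 15 min; then 8 (1.3 equiv), −78 °C; aq. NaHCO3; chromatography
Reagents that add atoms: none
Why: Vinylogous Mukaiyama aldol: TiCl4 locks the ketone and the benzyloxy oxygen in a five-membered chelate so the furan C5 attacks the face anti to the C3 ester (C4 becomes S), and an antiperiplanar open transition state with the furan ester turned away from the chelate sets the adjacent quaternary C5 as R.

Step 6
Reactants: 9 butenolide aldol adduct
Product: 10 di-tert-butyl (2S,3S)-2-[(2R)-2-(tert-butoxycarbonyl)-5-oxooxolan-2-yl]-2,3-dihydroxybutanedioate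
Conditions: H2 (1 atm), 10% Pd/C, EtOAc/EtOH 1:1, rt
Reagents that add atoms: none
Why: Catalytic hydrogenation saturates the cis-disubstituted butenolide alkene and hydrogenolyses the benzyl ether in one operation, while tert-butyl esters and lactone are inert and no stereocentre is touched.

Step 7
Reactants: 10 lactone diol
Product: 11 di-tert-butyl (2S,3S)-2-[(2R)-2-(tert-butoxycarbonyl)-5-oxooxolan-2-yl]-2,3-bis(trimethylsilyloxy)butanedioate
Conditions: Me3SiOTf (3 equiv), 2,6-lutidine (4 equiv), CH2Cl2, −78 to 0 °C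
Reagents that add atoms: trimethylsilyl trifluoromethanesulfonate, C[Si](C)(C)OS(=O)(=O)C(F)(F)F
Why: O-Silylation with the small, highly electrophilic silyl triflate caps both the secondary and the hindered tertiary hydroxyl so that no acidic proton consumes the organolithium in step 17.

Step 8
Reactants: 12 (R)-4-benzyl-3-propanoyloxazolidin-2-one
Product: 14 (R)-4-benzyl-3-[(S)-2-methyl-3-phenylpropanoyl]oxazolidin-2-one, via sodium enolate 13 (not isolated)
Conditions: NaN(SiMe3)2, THF, −78 °C; BnBr, −78 to −40 °C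
Reagents that add atoms: benzyl bromide, BrCc1ccccc1
Why: Evans asymmetric alkylation: the chelated (Z)-sodium enolate is benzylated on the face opposite the auxiliary benzyl group, giving the (S)-α-methyl centre with high diastereoselectivity.

Step 9
Reactants: 14 (R)-4-benzyl-3-[(S)-2-methyl-3-phenylpropanoyl]oxazolidin-2-one
Product: 15 (S)-2-methyl-3-phenylpropan-1-ol
Conditions: LiBH4, MeOH (1 equiv), Et2O, 0 °C
Reagents that add atoms: none
Why: Reductive cleavage of the exocyclic imide carbonyl by borohydride releases the primary alcohol without epimerisation and returns the auxiliary.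

Step 10
Reactants: 15 (S)-2-methyl-3-phenylpropan-1-ol
Product: 16 (S)-2-methyl-3-phenylpropanal
Conditions: Dess–Martin periodinane, CH2Cl2, 0 °C to rt; used crude at once
Reagents that add atoms: none
Why: Dess–Martin oxidation under neutral conditions gives the α-branched aldehyde without racemisation.

Step 11
Reactants: 16 (S)-2-methyl-3-phenylpropanal
Product: 17 ethyl (2E,4S)-2,4-dimethyl-5-phenylpent-2-enoate
Conditions: Ph3P=C(Me)CO2Et, CH2Cl2, rt
Reagents that add atoms: ethyl 2-(triphenylphosphoranylidene)propanoate, CCOC(=O)C(C)=P(c1ccccc1)(c1ccccc1)c1ccccc1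
Why: Wittig olefination with the stabilised α-branched ylide gives the (E)-trisubstituted enoate at room temperature without epimerising the neighbouring stereocentre.

Step 12
Reactants: 17 ethyl (2E,4S)-2,4-dimethyl-5-phenylpent-2-enoate
Product: 18 (2E,4S)-2,4-dimethyl-5-phenylpent-2-en-1-ol
Conditions: i-Bu2AlH (2.2 equiv), CH2Cl2, −78 °C
Reagents that add atoms: none
Why: Hydride 1,2-reduction of the enoate with excess aluminium hydride at low temperature gives the allylic alcohol with the alkene geometry intact.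

Step 13
Reactants: 18 (2E,4S)-2,4-dimethyl-5-phenylpent-2-en-1-ol
Product: 19 (2E,4S)-2,4-dimethyl-5-phenylpent-2-enal
Conditions: Dess–Martin periodinane, CH2Cl2, 0 °C
Reagents that add atoms: none
Why: Dess–Martin oxidation of the allylic alcohol gives the enal with retention of the E geometry.

Step 14
Reactants: 19 (2E,4S)-2,4-dimethyl-5-phenylpent-2-enal
Product: 20 [(2S,3E)-2,4-dimethylhexa-3,5-dien-1-yl]benzene
Conditions: Ph3PCH3Br (1.3 equiv), KOtBu (1.2 equiv), THF, 0 °C; then 19, −78 to 0 °C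
Reagents that add atoms: methyltriphenylphosphonium bromide, C[P+](c1ccccc1)(c1ccccc1)c1ccccc1.[Br-]
Why: Wittig methylenation with the non-stabilised ylide (phosphonium salt in slight excess over base, so no γ-deprotonation) converts the enal into the 1,3-diene.

Step 15
Reactants: 20 [(2S,3E)-2,4-dimethylhexa-3,5-dien-1-yl]benzene
Product: 22 (3E,5S)-3,5-dimethyl-6-phenylhex-3-en-1-ol, via B-alkyl-9-BBN borane 21 (not isolated)
Conditions: 9-BBN (1.2 equiv), THF, 0 °C to rt; then NaOH, H2O2, 0 °C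
Reagents that add atoms: hydrogen peroxide, OO
Why: Brown hydroboration–oxidation: the bulky borane adds only to the terminal monosubstituted alkene with anti-Markovnikov regiochemistry and leaves the trisubstituted E alkene untouched.

Step 16
Reactants: 22 (3E,5S)-3,5-dimethyl-6-phenylhex-3-en-1-ol
Product: 23 [(2S,3E)-6-iodo-2,4-dimethylhex-3-en-1-yl]benzene
Conditions: I2, PPh3, imidazole, CH2Cl2, 0 °C
Reagents that add atoms: iodine, II
Why: Appel-type iodination (Garegg–Samuelsson conditions) converts the primary alcohol into the iodide by SN2 displacement of the oxyphosphonium group.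

Step 17
Reactants: 23 [(2S,3E)-6-iodo-2,4-dimethylhex-3-en-1-yl]benzene; 11 bis-silylated lactone triester
Product: 25 di-tert-butyl (2S,3S)-2-[(2R)-2-(tert-butoxycarbonyl)-5-[(3E,5S)-3,5-dimethyl-6-phenylhex-3-en-1-yl]-5-hydroxyoxolan-2-yl]-2,3-bis(trimethylsilyloxy)butanedioate (lactol; both anomers), via alkyllithium 24 (not isolated)
Conditions: 23 (1.5 equiv), t-BuLi (3.1 equiv), Et2O, −78 °C; then 11 (1 equiv), THF, −78 °C; AcOH quench at −78 °C
Reagents that add atoms: none
Why: Iodine–lithium exchange gives the primary alkyllithium, which undergoes a single acyl addition to the unhindered γ-lactone carbonyl because the lithium hemiketalate is stable at −78 °C and the tert-butyl esters on congested carbons do not react.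

Step 18
Reactants: 25 lactol
Product: 27 tri-tert-butyl (1S,3S,4S,5R)-1-[(3E,5S)-3,5-dimethyl-6-phenylhex-3-en-1-yl]-4-hydroxy-2,8-dioxabicyclo[3.2.1]octane-3,4,5-tricarboxylate, via desilylated lactol 26 (not isolated)
Conditions: p-TsOH·H2O (0.3 equiv), CH2Cl2/MeOH 10:1, rt
Reagents that add atoms: none
Why: Acid-catalysed desilylation and intramolecular ketalisation: the hemiketal equilibrates through its oxocarbenium ion to the thermodynamically preferred 2,8-dioxabicyclo[3.2.1]octane by closure with the C3 hydroxyl, and the bridgehead C1 configuration (S) is dictated by C3 and C5.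

Step 19
Reactants: 27 bicyclic tri-tert-butyl ester
Product: 28 (1S,3S,4S,5R)-1-[(3E,5S)-3,5-dimethyl-6-phenylhex-3-en-1-yl]-4-hydroxy-2,8-dioxabicyclo[3.2.1]octane-3,4,5-tricarboxylic acid
Conditions: CF3CO2H/CH2Cl2 1:3, rt; reversed-phase HPLC
Reagents that add atoms: none
Why: Acidolysis (E1 loss of isobutene) cleaves the three tert-butyl esters, while the internal ketal, the tertiary alcohol and the trisubstituted alkene are expected to tolerate dilute acid at room temperature.

## Compound list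

1 | (−)-di-tert-butyl D-tartrate, di-tert-butyl (2S,3S)-2,3-dihydroxybutanedioate | CC(C)(C)OC(=O)[C@@H](O)[C@H](O)C(=O)OC(C)(C)C | starting material
2 | di-tert-butyl (4S,5S)-2,2-dibutyl-1,3,2-dioxastannolane-4,5-dicarboxylate (stannylene acetal) | CCCC[Sn]1(CCCC)O[C@H](C(=O)OC(C)(C)C)[C@@H](C(=O)OC(C)(C)C)O1 | intermediate
3 | di-tert-butyl (2S,3S)-2-(benzyloxy)-3-hydroxybutanedioate | CC(C)(C)OC(=O)[C@@H](O)[C@H](OCc1ccccc1)C(=O)OC(C)(C)C | intermediate
4 | di-tert-butyl (2S)-2-(benzyloxy)-3-oxobutanedioate | CC(C)(C)OC(=O)C(=O)[C@H](OCc1ccccc1)C(=O)OC(C)(C)C | intermediate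
5 | furan-2(5H)-one | O=C1OCC=C1 | starting material
6 | 2-(triisopropylsilyloxy)furan | CC(C)[Si](Oc1ccco1)(C(C)C)C(C)C | intermediate
7 | 5-lithio-2-(triisopropylsilyloxy)furan | [Li]c1ccc(O[Si](C(C)C)(C(C)C)C(C)C)o1 | intermediate
8 | tert-butyl 5-(triisopropylsilyloxy)furan-2-carboxylate | CC(C)(C)OC(=O)c1ccc(O[Si](C(C)C)(C(C)C)C(C)C)o1 | intermediate
9 | di-tert-butyl (2S,3S)-2-(benzyloxy)-3-[(2R)-2-(tert-butoxycarbonyl)-5-oxo-2,5-dihydrofuran-2-yl]-3-hydroxybutanedioate | O=C1C=C[C@@](C(=O)OC(C)(C)C)(O1)[C@](O)(C(=O)OC(C)(C)C)[C@@H](C(=O)OC(C)(C)C)OCc1ccccc1 | intermediate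
10 | di-tert-butyl (2S,3S)-2-[(2R)-2-(tert-butoxycarbonyl)-5-oxooxolan-2-yl]-2,3-dihydroxybutanedioate | O=C1CC[C@@](C(=O)OC(C)(C)C)(O1)[C@](O)(C(=O)OC(C)(C)C)[C@@H](C(=O)OC(C)(C)C)O | intermediate
11 | di-tert-butyl (2S,3S)-2-[(2R)-2-(tert-butoxycarbonyl)-5-oxooxolan-2-yl]-2,3-bis(trimethylsilyloxy)butanedioate | O=C1CC[C@@](C(=O)OC(C)(C)C)(O1)[C@](O[Si](C)(C)C)(C(=O)OC(C)(C)C)[C@@H](C(=O)OC(C)(C)C)O[Si](C)(C)C | intermediate
12 | (R)-4-benzyl-3-propanoyloxazolidin-2-one | CCC(=O)N1[C@H](Cc2ccccc2)COC1=O | starting material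
13 | sodium (Z)-enolate of 12 | C/C=C(\[O-])N1[C@H](Cc2ccccc2)COC1=O.[Na+] | intermediate
14 | (R)-4-benzyl-3-[(S)-2-methyl-3-phenylpropanoyl]oxazolidin-2-one | C[C@@H](Cc1ccccc1)C(=O)N1[C@H](Cc2ccccc2)COC1=O | intermediate
15 | (S)-2-methyl-3-phenylpropan-1-ol | C[C@@H](Cc1ccccc1)CO | intermediate
16 | (S)-2-methyl-3-phenylpropanal | C[C@@H](Cc1ccccc1)C=O | intermediate
17 | ethyl (2E,4S)-2,4-dimethyl-5-phenylpent-2-enoate | CCOC(=O)/C(C)=C/[C@@H](C)Cc1ccccc1 | intermediate
18 | (2E,4S)-2,4-dimethyl-5-phenylpent-2-en-1-ol | OC/C(C)=C/[C@@H](C)Cc1ccccc1 | intermediate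
19 | (2E,4S)-2,4-dimethyl-5-phenylpent-2-enal | O=C/C(C)=C/[C@@H](C)Cc1ccccc1 | intermediate
20 | [(2S,3E)-2,4-dimethylhexa-3,5-dien-1-yl]benzene | C=C/C(C)=C/[C@@H](C)Cc1ccccc1 | intermediate
21 | 9-[(3E,5S)-3,5-dimethyl-6-phenylhex-3-en-1-yl]-9-borabicyclo[3.3.1]nonane | B1(CC/C(C)=C/[C@@H](C)Cc2ccccc2)C2CCCC1CCC2 | intermediate
22 | (3E,5S)-3,5-dimethyl-6-phenylhex-3-en-1-ol | OCC/C(C)=C/[C@@H](C)Cc1ccccc1 | intermediate
23 | [(2S,3E)-6-iodo-2,4-dimethylhex-3-en-1-yl]benzene | ICC/C(C)=C/[C@@H](C)Cc1ccccc1 | intermediate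
24 | [(3E,5S)-3,5-dimethyl-6-phenylhex-3-en-1-yl]lithium | [Li]CC/C(C)=C/[C@@H](C)Cc1ccccc1 | intermediate
25 | di-tert-butyl (2S,3S)-2-[(2R)-2-(tert-butoxycarbonyl)-5-[(3E,5S)-3,5-dimethyl-6-phenylhex-3-en-1-yl]-5-hydroxyoxolan-2-yl]-2,3-bis(trimethylsilyloxy)butanedioate (lactol, both anomers) | C/C(=C\[C@@H](C)Cc1ccccc1)CCC1(O)CC[C@@](C(=O)OC(C)(C)C)(O1)[C@](O[Si](C)(C)C)(C(=O)OC(C)(C)C)[C@@H](C(=O)OC(C)(C)C)O[Si](C)(C)C | intermediate
26 | di-tert-butyl (2S,3S)-2-[(2R)-2-(tert-butoxycarbonyl)-5-[(3E,5S)-3,5-dimethyl-6-phenylhex-3-en-1-yl]-5-hydroxyoxolan-2-yl]-2,3-dihydroxybutanedioate (desilylated lactol) | C/C(=C\[C@@H](C)Cc1ccccc1)CCC1(O)CC[C@@](C(=O)OC(C)(C)C)(O1)[C@](O)(C(=O)OC(C)(C)C)[C@@H](C(=O)OC(C)(C)C)O | intermediate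
27 | tri-tert-butyl (1S,3S,4S,5R)-1-[(3E,5S)-3,5-dimethyl-6-phenylhex-3-en-1-yl]-4-hydroxy-2,8-dioxabicyclo[3.2.1]octane-3,4,5-tricarboxylate | C/C(=C\[C@@H](C)Cc1ccccc1)CC[C@@]12CC[C@@](C(=O)OC(C)(C)C)(O1)[C@](O)(C(=O)OC(C)(C)C)[C@@H](C(=O)OC(C)(C)C)O2 | intermediate
28 | (1S,3S,4S,5R)-1-[(3E,5S)-3,5-dimethyl-6-phenylhex-3-en-1-yl]-4-hydroxy-2,8-dioxabicyclo[3.2.1]octane-3,4,5-tricarboxylic acid (CNP0217737.2) | C/C(=C\[C@@H](C)Cc1ccccc1)CC[C@@]12CC[C@@](C(=O)O)(O1)[C@](O)(C(=O)O)[C@@H](C(=O)O)O2 | target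

## Totals and risks

Total step count: 19. Longest linear sequence: 12 steps (12 to 28, steps 8–19).

**Step 5 (vinylogous aldol).** Two adjacent quaternary centres are made in one step. Keto ester 4 is enolisable, so its ee can erode, and the chelate-controlled facial sense and the C5 selectivity are predicted, not guaranteed. The fallback sets out from 1 and comes back at 28 by reversing the polarity of the C4–C5 aldol. Compound 1 is converted with 2,2-dimethoxypropane and catalytic p-TsOH into di-tert-butyl (4S,5S)-2,2-dimethyl-1,3-dioxolane-4,5-dicarboxylate F1. Deprotonation with LiN(i-Pr)2 in THF/HMPA at −78 °C gives its lithium enolate F2. This is added to di-tert-butyl 2-oxopentanedioate F3, made from 2-oxoglutaric acid and tert-butyl 2,2,2-trichloroacetimidate. Attack anti to the neighbouring ester sets C4, and the tertiary alkoxide closes onto the distal ester to give the acetonide-protected lactone triester F4, whose C5 epimers are separated. Alkyllithium 24 is then added as in step 17 to give the acetonide-protected lactol F5. Treatment with CF3CO2H/CH2Cl2/H2O removes the acetonide and tert-butyl groups and closes the ketal to 28.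

**Step 17 (single addition of 24 to lactone 11).** Over-addition, ester attack or enolisation would waste the nine-step side chain. The fallback sets out from 11 and comes back at 25. Lactone 11 is reduced with i-Bu2AlH at −78 °C to the C1 lactol F6. Alkyllithium 24 (2.5 equiv) adds to its ring-opened aldehyde form to give the 1,4-diol F7. Dess–Martin oxidation of the secondary alcohol then gives the γ-hydroxy ketone, which closes to 25.

**Step 18 (ketalisation).** The C3 and C4 hydroxyls can together capture C1 and give the isomeric 6,8-dioxabicyclo[3.2.1]octane instead. The fallback sets out from 25 and comes back at 27. Only the secondary C3 silyl ether is cleaved (K2CO3, MeOH, 0 °C) to give the C4-O-silyl lactol F8. With the tertiary C4 oxygen still blocked, camphorsulfonic acid in CH2Cl2 over 4 Å sieves can only close the C3–O/C5–O ketal, giving the C4-O-silyl bicyclic ketal F9. Bu4NF/AcOH in THF then gives 27.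

## Further compounds

F1 | step 5 | di-tert-butyl (4S,5S)-2,2-dimethyl-1,3-dioxolane-4,5-dicarboxylate | CC1(C)O[C@H](C(=O)OC(C)(C)C)[C@@H](C(=O)OC(C)(C)C)O1
F2 | step 5 | lithium enolate of F1 | CC1(C)O[C@H](C(=O)OC(C)(C)C)C(=C([O-])OC(C)(C)C)O1.[Li+]
F3 | step 5 | di-tert-butyl 2-oxopentanedioate | CC(C)(C)OC(=O)CCC(=O)C(=O)OC(C)(C)C
F4 | step 5 | di-tert-butyl (4S,5S)-4-[(2R)-2-(tert-butoxycarbonyl)-5-oxooxolan-2-yl]-2,2-dimethyl-1,3-dioxolane-4,5-dicarboxylate | O=C1CC[C@@](C(=O)OC(C)(C)C)(O1)[C@@]2(C(=O)OC(C)(C)C)OC(C)(C)O[C@@H]2C(=O)OC(C)(C)C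
F5 | step 5 | di-tert-butyl (4S,5S)-4-[(2R)-2-(tert-butoxycarbonyl)-5-[(3E,5S)-3,5-dimethyl-6-phenylhex-3-en-1-yl]-5-hydroxyoxolan-2-yl]-2,2-dimethyl-1,3-dioxolane-4,5-dicarboxylate | C/C(=C\[C@@H](C)Cc1ccccc1)CCC1(O)CC[C@@](C(=O)OC(C)(C)C)(O1)[C@@]2(C(=O)OC(C)(C)C)OC(C)(C)O[C@@H]2C(=O)OC(C)(C)C
F6 | step 17 | di-tert-butyl (2S,3S)-2-[(2R)-2-(tert-butoxycarbonyl)-5-hydroxyoxolan-2-yl]-2,3-bis(trimethylsilyloxy)butanedioate | OC1CC[C@@](C(=O)OC(C)(C)C)(O1)[C@](O[Si](C)(C)C)(C(=O)OC(C)(C)C)[C@@H](C(=O)OC(C)(C)C)O[Si](C)(C)C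
F7 | step 17 | tri-tert-butyl (1S,2S,3R,9E,11S)-3,6-dihydroxy-9,11-dimethyl-12-phenyl-1,2-bis(trimethylsilyloxy)dodec-9-ene-1,2,3-tricarboxylate (both C6 epimers) | C/C(=C\[C@@H](C)Cc1ccccc1)CCC(O)CC[C@@](C(=O)OC(C)(C)C)(O)[C@](O[Si](C)(C)C)(C(=O)OC(C)(C)C)[C@@H](C(=O)OC(C)(C)C)O[Si](C)(C)C
F8 | step 18 | di-tert-butyl (2S,3S)-2-[(2R)-2-(tert-butoxycarbonyl)-5-[(3E,5S)-3,5-dimethyl-6-phenylhex-3-en-1-yl]-5-hydroxyoxolan-2-yl]-3-hydroxy-2-(trimethylsilyloxy)butanedioate | C/C(=C\[C@@H](C)Cc1ccccc1)CCC1(O)CC[C@@](C(=O)OC(C)(C)C)(O1)[C@](O[Si](C)(C)C)(C(=O)OC(C)(C)C)[C@@H](C(=O)OC(C)(C)C)O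
F9 | step 18 | tri-tert-butyl (1S,3S,4S,5R)-1-[(3E,5S)-3,5-dimethyl-6-phenylhex-3-en-1-yl]-4-(trimethylsilyloxy)-2,8-dioxabicyclo[3.2.1]octane-3,4,5-tricarboxylate | C/C(=C\[C@@H](C)Cc1ccccc1)CC[C@@]12CC[C@@](C(=O)OC(C)(C)C)(O1)[C@](O[Si](C)(C)C)(C(=O)OC(C)(C)C)[C@@H](C(=O)OC(C)(C)C)O2
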